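**Retrosynthetic overview**
- The C3'–alkenyl bond is cut last: Suzuki–Miyaura coupling of bromoisoflavone 12 with (R,Z)-alkenylboronate 16. The stereocentre comes unchanged from (R)-citronellal 13, and the Z geometry from trans-hydroboration of alkyne 15.
- The strategy rests on ring A (C4a, C5, C6, C7, C8, C8a), which carries one substituent only, the C7 hydroxyl para to C4a. This is the pattern a 1-methoxy-3-silyloxybuta-1,3-diene leaves when it adds across C4a=C8a.
- Key disconnection: C4a–C5 and C8–C8a. Ring A is annulated by [4+2] cycloaddition onto the sulfinyl-bearing C4a=C8a bond of the finished pyranone 6, then aromatised by loss of methanol, the silyl group and PhSOH, with no oxidant.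
- Pyranone 6 (ring C) comes from β-ketosulfoxide 4 (arylacetate 2 plus lithiated sulfoxide 3) and two one-carbon units from DMF dimethyl acetal.
- Ring order: ring B is bought with 1, ring C is made in step 3, ring A in step 4; then O-demethylation, MOM protection, coupling and deprotection.

Key step: step 4

Remark: all sulfinyl compounds are used racemic at sulfur. That centre is expelled in step 4 and has no bearing on C3 of the side chain, the only stereocentre of the target (R, read from the SMILES; alkene Z).

**Route**

Step 1
Reactants: 1 2-(3-bromo-4-methoxyphenyl)acetic acid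
Product: 2 methyl 2-(3-bromo-4-methoxyphenyl)acetate
Conditions: MeOH, H2SO4 (cat.), reflux
Reagents that add atoms: methanol, CO
Why: Fischer esterification of an unhindered arylacetic acid; the aryl bromide and the aryl methyl ether are inert to hot acidic methanol.

Step 2
Reactants: 2 methyl 2-(3-bromo-4-methoxyphenyl)acetate; 3 methyl phenyl sulfoxide (racemic)
Product: 4 1-(3-bromo-4-methoxyphenyl)-3-(phenylsulfinyl)propan-2-one (racemic at sulfur)
Conditions: 3 (2.2 equiv), LiN(iPr)2 (2.2 equiv), THF, −78 °C; then 2, −78 → 0 °C; aq NH4Cl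
Reagents that add atoms: none
Why: Claisen-type acylation of an α-sulfinyl carbanion by an ester, run with two equivalents of carbanion because the β-ketosulfoxide formed is deprotonated at once; low temperature should favour carbonyl addition over enolisation of 2, and the aryl bromide does not exchange with these stabilised lithium species at −78 °C.

Step 3
Reactants: 4 1-(3-bromo-4-methoxyphenyl)-3-(phenylsulfinyl)propan-2-one
Product: 6 3-(3-bromo-4-methoxyphenyl)-5-(phenylsulfinyl)-4H-pyran-4-one (racemic at sulfur), via bis-enaminone 5 (not isolated)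
Conditions: Me2NCH(OMe)2 (6 equiv), toluene, 100 °C; evaporate; 1 M aq H2SO4, THF, 40 °C
Reagents that add atoms: N,N-dimethylformamide dimethyl acetal, COC(OC)N(C)C; water, O
Why: Double aminomethylenation of the two activated methylene groups (the sulfinyl-flanked one first, the benzylic one on heating) should give 5, and aqueous acid hydrolyses one enamine to an enol whose oxygen adds to the other enaminone and expels dimethylamine, the usual condensation–cyclisation route from 1,3-disubstituted acetones to 3,5-disubstituted 4-pyranones; the vinyl sulfoxide has no sp3 β-hydrogen and should survive the heating.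

Step 4
Reactants: 6 3-(3-bromo-4-methoxyphenyl)-5-(phenylsulfinyl)-4H-pyran-4-one; 7 trans-1-methoxy-3-(trimethylsilyloxy)buta-1,3-diene
Product: 10 3-(3-bromo-4-methoxyphenyl)-7-hydroxy-4H-chromen-4-one (3'-bromo-7-hydroxy-4'-methoxyisoflavone), via sulfinyl cycloadduct 8 (not isolated), via sulfinyl enone 9 (not isolated)
Conditions: 7 (3 equiv), ZnBr2 (1.2 equiv), CH2Cl2, −20 °C → rt; 0.5 M aq HCl, THF, 0 °C; toluene, 80 °C
Reagents that add atoms: none
Why: Proposed new method: ZnBr2 chelated between the C4 carbonyl and sulfinyl oxygens of 6 lowers the LUMO of the C4a=C8a bond, so that the nucleophilic CH2 terminus of 7 bonds to C8a (β to both acceptors) and the methoxy-bearing terminus to C4a, by a concerted asynchronous normal-demand [4+2] cycloaddition or its stepwise Michael–ring-closure limit, either of which gives cis-fused adduct 8. The closest known reaction type is the Diels–Alder reaction of sulfinyl-activated enones and of 3-acceptor-substituted chromones with 1-methoxy-3-silyloxybutadienes, followed by sulfoxide elimination and aromatisation; a monocyclic 3-aryl-4-pyranone has not been used in it. Ring A is closed by intermolecular [4+2] annulation, the C4a–C5 and C8–C8a bonds forming in one operation on the same face of the pyranone. Cold dilute acid then hydrolyses the silyl enol ether and expels methanol by β-elimination to give enone 9, and on warming the C4a sulfinyl group leaves with the cis hydrogen on C8a (syn-elimination of PhSOH), after which the 7-oxo-7,8-dihydro tautomer enolises to phenol 10; no stereocentre remains, those of 8 and 9 and the sulfur centre being destroyed. The step needs three selectivities: the hydroxyl at C7 and not C6, which comes from the diene's CH2 terminus seeking C8a; reaction at C4a=C8a and not at the aryl-bearing C2=C3 bond, which comes from the sulfinyl group sitting on C4a only; and sulfoxide elimination toward C8a, which is secured by making C5 sp2 (loss of methanol) before the thermolysis, since an sp3 C5–H would compete and end in opening of ring C.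

Step 5
Reactants: 10 3-(3-bromo-4-methoxyphenyl)-7-hydroxy-4H-chromen-4-one
Product: 11 3-(3-bromo-4-hydroxyphenyl)-7-hydroxy-4H-chromen-4-one
Conditions: BBr3 (4 equiv), CH2Cl2, −78 °C → rt; H2O
Reagents that add atoms: none
Why: Lewis-acid cleavage of an aryl methyl ether (boron coordinates the ether oxygen and bromide removes the methyl group by SN2), done before any alkene is present; the chromone and the aryl bromide are stable and the excess covers complexation by the carbonyl and the free phenol.

Step 6
Reactants: 11 3-(3-bromo-4-hydroxyphenyl)-7-hydroxy-4H-chromen-4-one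
Product: 12 3-[3-bromo-4-(methoxymethoxy)phenyl]-7-(methoxymethoxy)-4H-chromen-4-one
Conditions: NaH (2.5 equiv), MOMCl (2.5 equiv), DMF, 0 °C → rt
Reagents that add atoms: chloromethyl methyl ether, COCCl
Why: Williamson-type O-alkylation of both phenoxides with an α-chloro ether; the acetals keep the phenols neutral in the basic coupling and come off later under mild acid.

Step 7
Reactants: 13 (R)-citronellal
Product: 15 (R)-3,7-dimethyloct-6-en-1-yne, via enol nonaflate 14 (not isolated)
Conditions: C4F9SO2F (1.3 equiv), phosphazene base P2-Et (2.5 equiv), DMF, −20 °C → rt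
Reagents that add atoms: none
Why: Enol sulfonate formation followed by β-elimination: the phosphazene base enolises the aldehyde, the enolate is O-sulfonylated to 14, and a second equivalent of base removes the vinylic hydrogen on C2 and expels nonaflate, giving the terminal alkyne with all ten carbons and without involving C3, whose R configuration is carried over from 13.

Step 8
Reactants: 15 (R)-3,7-dimethyloct-6-en-1-yne
Product: 16 2-[(1Z,3R)-3,7-dimethylocta-1,6-dien-1-yl]-4,4,5,5-tetramethyl-1,3,2-dioxaborolane
Conditions: HBpin (1 equiv), 15 (1.2 equiv), [Rh(cod)Cl]2 (1.5 mol %), P(i-Pr)3 (6 mol %), Et3N (1 equiv), cyclohexane, rt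
Reagents that add atoms: pinacolborane, [H]B1OC(C)(C)C(C)(C)O1
Why: Rhodium-catalysed anti-Markovnikov trans-hydroboration of a terminal alkyne, in which a rhodium vinylidene formed by 1,2-hydrogen shift places boron cis to the C3 substituent and so should give the Z-alkenylboronate; the trisubstituted alkene should not react at room temperature and C3 is untouched.

Step 9
Reactants: 12 3-[3-bromo-4-(methoxymethoxy)phenyl]-7-(methoxymethoxy)-4H-chromen-4-one; 16 2-[(1Z,3R)-3,7-dimethylocta-1,6-dien-1-yl]-4,4,5,5-tetramethyl-1,3,2-dioxaborolane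
Product: 17 3-{3-[(1Z,3R)-3,7-dimethylocta-1,6-dien-1-yl]-4-(methoxymethoxy)phenyl}-7-(methoxymethoxy)-4H-chromen-4-one
Conditions: 16 (1.5 equiv), Pd(OAc)2 (5 mol %), SPhos (10 mol %), K3PO4 (3 equiv), THF–H2O (10:1), 60 °C
Reagents that add atoms: none
Why: Suzuki–Miyaura coupling, in which oxidative addition of zerovalent palladium into the C3'–Br bond, transmetalation of the alkenylboronate and reductive elimination proceed with retention of the Z geometry; the electron-rich biarylphosphine suits the ortho-alkoxy aryl bromide, and the acetals and the chromone tolerate the phosphate base.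

Step 10
Reactants: 17 3-{3-[(1Z,3R)-3,7-dimethylocta-1,6-dien-1-yl]-4-(methoxymethoxy)phenyl}-7-(methoxymethoxy)-4H-chromen-4-one
Product: 18 3-{3-[(1Z,3R)-3,7-dimethylocta-1,6-dien-1-yl]-4-hydroxyphenyl}-7-hydroxy-4H-chromen-4-one (CNP0200226.1)
Conditions: NaHSO4 on SiO2, CH2Cl2, rt, light excluded
Reagents that add atoms: none
Why: Acid-catalysed cleavage of the two phenolic methoxymethyl acetals on a mild heterogeneous acid at room temperature, chosen so that the Z-alkene ortho to the freed phenol and the trisubstituted alkene are not protonated.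

**Compound list**
1 | 2-(3-bromo-4-methoxyphenyl)acetic acid | COc1ccc(CC(=O)O)cc1Br | starting material
2 | methyl 2-(3-bromo-4-methoxyphenyl)acetate | COC(=O)Cc1ccc(OC)c(Br)c1 | intermediate
3 | methyl phenyl sulfoxide (racemic) | CS(=O)c1ccccc1 | starting material
4 | 1-(3-bromo-4-methoxyphenyl)-3-(phenylsulfinyl)propan-2-one (racemic at sulfur) | COc1ccc(CC(=O)CS(=O)c2ccccc2)cc1Br | intermediate
5 | 2-(3-bromo-4-methoxyphenyl)-1,5-bis(dimethylamino)-4-(phenylsulfinyl)penta-1,4-dien-3-one (alkene geometries undefined, not isolated) | CN(C)C=C(C(=O)C(=CN(C)C)S(=O)c1ccccc1)c1ccc(OC)c(Br)c1 | intermediate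
6 | 3-(3-bromo-4-methoxyphenyl)-5-(phenylsulfinyl)-4H-pyran-4-one (racemic at sulfur) | O=c1c(-c2ccc(OC)c(Br)c2)cocc1S(=O)c1ccccc1 | intermediate
7 | trans-1-methoxy-3-(trimethylsilyloxy)buta-1,3-diene | CO/C=C/C(=C)O[Si](C)(C)C | starting material
8 | 3-(3-bromo-4-methoxyphenyl)-5-methoxy-4a-(phenylsulfinyl)-7-(trimethylsilyloxy)-4a,5,8,8a-tetrahydro-4H-chromen-4-one (racemic, cis-fused, mixture of epimers at C5 and sulfur, not isolated) | COC1C=C(O[Si](C)(C)C)CC2OC=C(c3ccc(OC)c(Br)c3)C(=O)C12S(=O)c1ccccc1 | intermediate
9 | 3-(3-bromo-4-methoxyphenyl)-4a-(phenylsulfinyl)-8,8a-dihydro-4H-chromene-4,7(4aH)-dione (racemic, cis-fused, not isolated) | O=C1C=CC2(S(=O)c3ccccc3)C(=O)C(c3ccc(OC)c(Br)c3)=COC2C1 | intermediate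
10 | 3-(3-bromo-4-methoxyphenyl)-7-hydroxy-4H-chromen-4-one | COc1ccc(-c2coc3cc(O)ccc3c2=O)cc1Br | intermediate
11 | 3-(3-bromo-4-hydroxyphenyl)-7-hydroxy-4H-chromen-4-one | Oc1ccc(-c2coc3cc(O)ccc3c2=O)cc1Br | intermediate
12 | 3-[3-bromo-4-(methoxymethoxy)phenyl]-7-(methoxymethoxy)-4H-chromen-4-one | COCOc1ccc(-c2coc3cc(OCOC)ccc3c2=O)cc1Br | intermediate
13 | (R)-citronellal, (3R)-3,7-dimethyloct-6-enal | CC(C)=CCC[C@@H](C)CC=O | starting material
14 | (3R)-3,7-dimethylocta-1,6-dien-1-yl nonafluorobutane-1-sulfonate (E/Z mixture at C1=C2, not isolated) | CC(C)=CCC[C@@H](C)C=COS(=O)(=O)C(F)(F)C(F)(F)C(F)(F)C(F)(F)F | intermediate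
15 | (R)-3,7-dimethyloct-6-en-1-yne | CC(C)=CCC[C@@H](C)C#C | intermediate
16 | 2-[(1Z,3R)-3,7-dimethylocta-1,6-dien-1-yl]-4,4,5,5-tetramethyl-1,3,2-dioxaborolane | CC(C)=CCC[C@@H](C)/C=C\B1OC(C)(C)C(C)(C)O1 | intermediate
17 | 3-{3-[(1Z,3R)-3,7-dimethylocta-1,6-dien-1-yl]-4-(methoxymethoxy)phenyl}-7-(methoxymethoxy)-4H-chromen-4-one | CC(C)=CCC[C@@H](C)/C=C\c1cc(-c2coc3cc(OCOC)ccc3c2=O)ccc1OCOC | intermediate
18 | 3-{3-[(1Z,3R)-3,7-dimethylocta-1,6-dien-1-yl]-4-hydroxyphenyl}-7-hydroxy-4H-chromen-4-one | CC(C)=CCC[C@@H](C)/C=C\c1cc(-c2coc3cc(O)ccc3c2=O)ccc1O | target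

**Step count and risks**

Total: 10 steps. Longest linear sequence: 8 steps (steps 1–6, 9, 10); steps 7 and 8 form the side-chain branch.

Most likely to fail:

1. Step 4 (Proposed new method). The ring oxygen donates into the C4a=C8a bond, so the cycloaddition may be too slow and diene 7 may be consumed by ZnBr2 first. Alternatively the adduct may lose PhSOH toward C5 before methanol is expelled, which opens ring C. The fallback uses known chemistry, sets out from 1 and comes back at 10. Acid 1 and resorcinol are heated in BF3·OEt2 (Friedel–Crafts acylation at C4 of resorcinol) to give the deoxybenzoin 2-(3-bromo-4-methoxyphenyl)-1-(2,4-dihydroxyphenyl)ethan-1-one F1. In the same medium, DMF and MeSO2Cl at 70 °C formylate the benzylic carbon and close ring C onto the ortho hydroxyl, which gives 10.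

2. Step 2. The sulfinyl carbanion may deprotonate the acidic benzylic CH2 of ester 2 rather than add to its carbonyl group, returning 2 or its Claisen self-condensation product. The fallback sets out from 1 and comes back at 4, and puts the sulfur on by substitution rather than by acylation. Acid 1 with (COCl)2 and catalytic DMF gives 2-(3-bromo-4-methoxyphenyl)acetyl chloride F2. Excess diazomethane in Et2O at 0 °C gives 1-(3-bromo-4-methoxyphenyl)-3-diazopropan-2-one F3. HCl in Et2O converts it to 1-(3-bromo-4-methoxyphenyl)-3-chloropropan-2-one F4. Thiophenol and K2CO3 in acetone give 1-(3-bromo-4-methoxyphenyl)-3-(phenylthio)propan-2-one F5, and NaIO4 in aqueous methanol oxidises the sulfide to sulfoxide 4.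

3. Step 8. The alkenylrhodium intermediate may isomerise and erode the Z geometry, or a rhodium hydride may migrate into the trisubstituted alkene or the allylic C3–H. The fallback sets out from 15 (with 12) and comes back at 17, so that no alkenylboronate is needed. Sonogashira coupling of 12 with 15 (Pd(PPh3)2Cl2, CuI, Et3N, DMF, 70 °C) gives 3-{3-[(3R)-3,7-dimethyloct-6-en-1-yn-1-yl]-4-(methoxymethoxy)phenyl}-7-(methoxymethoxy)-4H-chromen-4-one F6. Semi-hydrogenation over Pd/CaCO3 poisoned with Pb(OAc)2 and quinoline (H2, 1 atm, EtOAc) adds hydrogen cis and gives 17.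

**Further compounds**
F1 | step 4 | 2-(3-bromo-4-methoxyphenyl)-1-(2,4-dihydroxyphenyl)ethan-1-one | COc1ccc(CC(=O)c2ccc(O)cc2O)cc1Br
F2 | step 2 | 2-(3-bromo-4-methoxyphenyl)acetyl chloride | COc1ccc(CC(=O)Cl)cc1Br
F3 | step 2 | 1-(3-bromo-4-methoxyphenyl)-3-diazopropan-2-one | COc1ccc(CC(=O)C=[N+]=[N-])cc1Br
F4 | step 2 | 1-(3-bromo-4-methoxyphenyl)-3-chloropropan-2-one | COc1ccc(CC(=O)CCl)cc1Br
F5 | step 2 | 1-(3-bromo-4-methoxyphenyl)-3-(phenylthio)propan-2-one | COc1ccc(CC(=O)CSc2ccccc2)cc1Br
F6 | step 8 | 3-{3-[(3R)-3,7-dimethyloct-6-en-1-yn-1-yl]-4-(methoxymethoxy)phenyl}-7-(methoxymethoxy)-4H-chromen-4-one | CC(C)=CCC[C@@H](C)C#Cc1cc(-c2coc3cc(OCOC)ccc3c2=O)ccc1OCOC
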